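A direct plan would acylate lithiated 1,2,3,4-tetramethoxybenzene with a methoxyacetyl Weinreb amide to ketone A1 and C-acylate its enolate with 2,4-bis(benzyloxy)benzoyl chloride to the 1,3-diketone A2.
It would then close ring C at O1–C8a by an oxidative (anodic) enol-O/aryl C–H coupling to the pentamethoxyflavone A3, and end with BCl3 to cleave the 5-OMe and both benzyl ethers.
Weakest steps: (a) the dehydrogenative O1–C8a ring closure, a reaction type not known for closing a 4-pyranone from a 1,3-diketone, which would have to oxidise ring A selectively beside a dibenzyloxyarene and an enolisable methine.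
(b) The final BCl3 step, which would have to remove one of five methyl ethers (a 5-OMe put in only to be taken off) and two benzyl groups on the finished skeleton, with the 3- and 6-OMe and benzyl-cation C-alkylation at risk.
(c) The crossed Claisen acylation, which would spend two equivalents of A1 and compete with O-acylation.

**Retrosynthetic overview**
Ring A is cut at C4a–C5 and C8–C8a: its contiguous C5(OH)–C6(OMe)–C7(OMe)–C8(OMe) unit is the four-carbon ring of dimethyl squarate, and C4a/C8a are C5/C6 of a 4-pyranone (ring C) that already carries the 3-OMe and ring B.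
Ring order: ring B (bought) and ring C (bought as 3-hydroxy-4-pyranone) are joined by Suzuki coupling; ring A is made last, C8–C8a by addition of the C6-lithiated pyranone to the squarate, C4a–C5 by thermal 4π ring opening/6π ring closure.
The ketene carbonyl becomes the 5-OH and the methylated carbinol the 8-OMe, so the route needs no oxidative O–aryl closure and no late demethylation; the last step is a neutral hydrogenolysis.

Key step: step 5

Assumption: 3-hydroxy-4H-pyran-4-one, dimethyl squarate and 2,4-bis(benzyloxy)phenylboronic acid are taken as catalogue compounds; ring B is carried as its bis(benzyl ether) because benzyl ethers tolerate the lithium amide and the thermolysis and leave by neutral hydrogenolysis.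

**Step 1**
Reactants: 1 3-hydroxy-4H-pyran-4-one (pyromeconic acid)
Product: 2 2-bromo-3-hydroxy-4H-pyran-4-one
Conditions: NBS (1.05 equiv), MeCN, 0 °C → rt
Reagents that add atoms: N-bromosuccinimide, O=C1CCC(=O)N1Br
Why: The enolic 3-hydroxy-4-pyranone should react with electrophilic bromine at C2, the carbon ortho to the hydroxyl and next to the ring oxygen (the position at which kojic acid and allomaltol are halogenated), so one monobromide is expected (electrophilic halogenation of an enol).

**Step 2**
Reactants: 2 2-bromo-3-hydroxy-4H-pyran-4-one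
Product: 3 2-bromo-3-methoxy-4H-pyran-4-one
Conditions: MeI (1.5 equiv), K2CO3 (1.5 equiv), acetone, 45 °C
Reagents that add atoms: iodomethane, CI
Why: The acidic enolic hydroxyl is deprotonated by carbonate and O-methylated (Williamson ether synthesis), which installs the future 3-OMe of the flavone and removes the acidic proton before the organometallic steps.

**Step 3**
Reactants: 3 2-bromo-3-methoxy-4H-pyran-4-one; 4 2,4-bis(benzyloxy)phenylboronic acid
Product: 5 2-[2,4-bis(benzyloxy)phenyl]-3-methoxy-4H-pyran-4-one
Conditions: Pd(OAc)2 (3 mol %), SPhos (6 mol %), K3PO4 (2 equiv), toluene/H2O 10:1, 80 °C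
Reagents that add atoms: none
Why: Suzuki–Miyaura coupling, in which the C–Br bond of the vinylogous acyl bromide should add quickly to zerovalent palladium and the electron-rich biarylphosphine should drive transmetalation and reductive elimination of the ortho-substituted boronic acid faster than its protodeboronation, forming the C2–C1′ bond of the flavone.

**Step 4**
Reactants: 5 2-[2,4-bis(benzyloxy)phenyl]-3-methoxy-4H-pyran-4-one; 6 dimethyl squarate (3,4-dimethoxycyclobut-3-ene-1,2-dione)
Product: 9 4-{6-[2,4-bis(benzyloxy)phenyl]-5-methoxy-4-oxo-4H-pyran-2-yl}-2,3,4-trimethoxycyclobut-2-en-1-one (racemic), via 6-lithiopyranone 7 (not isolated), via lithium cyclobutenolate 8 (not isolated)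
Conditions: LiTMP (lithium 2,2,6,6-tetramethylpiperidide, 1.1 equiv, from TMPH and n-BuLi), THF, −78 °C, 20 min; add to 6 (1.3 equiv), THF, −78 °C, 30 min; MeOTf (1.5 equiv), −78 → −20 °C; aq. NaHCO3
Reagents that add atoms: methyl trifluoromethanesulfonate, COS(=O)(=O)C(F)(F)F
Why: The hindered, non-nucleophilic amide should remove the C6–H next to the ring oxygen (the α-heteroatom site that lithium amides take in 3-substituted chromones, 4-quinolones and uracils), the vinyllithium should add 1,2 to one of the two equivalent carbonyl groups of the squarate at −78 °C, and the tertiary lithium alkoxide is O-methylated in the flask (deprotonative metalation / organolithium 1,2-addition to a squarate ester / alkoxide alkylation); the new carbinol centre is racemic and disappears in step 5.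

**Step 5**
Reactants: 9 4-{6-[2,4-bis(benzyloxy)phenyl]-5-methoxy-4-oxo-4H-pyran-2-yl}-2,3,4-trimethoxycyclobut-2-en-1-one
Product: 12 2-[2,4-bis(benzyloxy)phenyl]-5-hydroxy-3,6,7,8-tetramethoxy-4H-chromen-4-one, via dienylketene 10 (not isolated), via 4aH-chromenedione 11 (not isolated)
Conditions: p-xylene (0.02 M, degassed), 140 °C, 1 h, Ar
Reagents that add atoms: none
Why: On heating, the cyclobutenone should open by a conrotatory 4π electrocyclic reaction in which the donor methoxy group on the sp3 carbon rotates outward, so that the pyranonyl group sits inward (Z) in dienylketene 10. The electrophilic ketene carbon should then close onto C5 of the pyranone, the nucleophilic β-carbon of the vinylogous ester, by a 6π electrocyclisation that forms the C4a–C5 bond and ring A as the cyclohexadienone 11, and enolisation gives the aromatic ring. The closest known reaction type is the Moore rearrangement of 4-aryl-, 4-heteroaryl- and 4-alkenyl-4-alkoxycyclobutenones from squarate esters to annulated hydroquinone monoethers. No stereocentre is left: the racemic carbinol carbon of 9 becomes aromatic C8 and the transient C4a–H centre of 11 is lost on enolisation. The step needs the right direction of conrotation, secured by the outward preference of the alkoxy group, and a single site of closure, secured because the linking carbon (C8a) has the ring oxygen as its other neighbour. The oxygen pattern is then fixed by the mechanism: the ketene carbonyl ends as the 5-OH, hydrogen-bonded to the C4 carbonyl, and the methylated carbinol as the 8-OMe, with the squarate methoxy groups at C6 and C7.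

**Step 6**
Reactants: 12 2-[2,4-bis(benzyloxy)phenyl]-5-hydroxy-3,6,7,8-tetramethoxy-4H-chromen-4-one
Product: 13 2-(2,4-dihydroxyphenyl)-5-hydroxy-3,6,7,8-tetramethoxy-4H-chromen-4-one (5,2′,4′-trihydroxy-3,6,7,8-tetramethoxyflavone)
Conditions: H2 (1 atm), 10% Pd/C, EtOAc/MeOH 1:1, rt
Reagents that add atoms: none
Why: Catalytic hydrogenolysis of the two aryl benzyl ethers under neutral conditions should free the 2′- and 4′-OH, while the methyl ethers, the chelated 5-OH and the tetrasubstituted, cross-conjugated C2=C3 bond of the chromone stay untouched.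

**Compound list**
1 | 3-hydroxy-4H-pyran-4-one (pyromeconic acid) | O=c1ccocc1O | starting material
2 | 2-bromo-3-hydroxy-4H-pyran-4-one | O=c1ccoc(Br)c1O | intermediate
3 | 2-bromo-3-methoxy-4H-pyran-4-one | COc1c(Br)occc1=O | intermediate
4 | 2,4-bis(benzyloxy)phenylboronic acid | OB(O)c1ccc(OCc2ccccc2)cc1OCc1ccccc1 | starting material
5 | 2-[2,4-bis(benzyloxy)phenyl]-3-methoxy-4H-pyran-4-one | COc1c(-c2ccc(OCc3ccccc3)cc2OCc2ccccc2)occc1=O | intermediate
6 | dimethyl squarate (3,4-dimethoxycyclobut-3-ene-1,2-dione) | COC1=C(OC)C(=O)C1=O | starting material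
7 | {6-[2,4-bis(benzyloxy)phenyl]-5-methoxy-4-oxo-4H-pyran-2-yl}lithium | [Li]c1cc(=O)c(OC)c(-c2ccc(OCc3ccccc3)cc2OCc2ccccc2)o1 | intermediate
8 | lithium 1-{6-[2,4-bis(benzyloxy)phenyl]-5-methoxy-4-oxo-4H-pyran-2-yl}-2,3-dimethoxy-4-oxocyclobut-2-en-1-olate (racemic) | [Li+].[O-]C1(c2cc(=O)c(OC)c(-c3ccc(OCc4ccccc4)cc3OCc3ccccc3)o2)C(OC)=C(OC)C1=O | intermediate
9 | 4-{6-[2,4-bis(benzyloxy)phenyl]-5-methoxy-4-oxo-4H-pyran-2-yl}-2,3,4-trimethoxycyclobut-2-en-1-one (racemic) | COC1(c2cc(=O)c(OC)c(-c3ccc(OCc4ccccc4)cc3OCc3ccccc3)o2)C(OC)=C(OC)C1=O | intermediate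
10 | (3Z)-4-{6-[2,4-bis(benzyloxy)phenyl]-5-methoxy-4-oxo-4H-pyran-2-yl}-2,3,4-trimethoxybuta-1,3-dien-1-one | O=C=C(OC)/C(OC)=C(/OC)c1cc(=O)c(OC)c(-c2ccc(OCc3ccccc3)cc2OCc2ccccc2)o1 | intermediate
11 | 2-[2,4-bis(benzyloxy)phenyl]-3,6,7,8-tetramethoxy-4aH-chromene-4,5-dione (racemic) | COC1=C(OC)C(=O)C2C(=O)C(OC)=C(c3ccc(OCc4ccccc4)cc3OCc3ccccc3)OC2=C1OC | intermediate
12 | 2-[2,4-bis(benzyloxy)phenyl]-5-hydroxy-3,6,7,8-tetramethoxy-4H-chromen-4-one | COc1c(OC)c(O)c2c(=O)c(OC)c(-c3ccc(OCc4ccccc4)cc3OCc3ccccc3)oc2c1OC | intermediate
13 | 2-(2,4-dihydroxyphenyl)-5-hydroxy-3,6,7,8-tetramethoxy-4H-chromen-4-one (achiral) | COc1c(OC)c(O)c2c(=O)c(OC)c(-c3ccc(O)cc3O)oc2c1OC | target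

**Step count and risks**
Total step count: 6. Longest linear sequence: 6 steps (1 → 13); 4 and 6 are bought.

Steps most likely to fail:

Step 4. What may go wrong: loss of site control in the deprotonation (C5 next to the carbonyl, or a position on ring B, instead of C6), addition of the lithiated pyranone to unreacted 5, and methylation at the pyranone carbonyl oxygen or at the amine instead of the hindered alkoxide. The fallback sets out from 5 and comes back at 9. Zincation of 5 with TMPZnCl·LiCl (THF, 25 °C), a mild amide base class with close precedent for metalation of chromones and 4-pyranones next to the ring oxygen, would give {6-[2,4-bis(benzyloxy)phenyl]-5-methoxy-4-oxo-4H-pyran-2-yl}zinc chloride F1. Iodine would convert it into 2-[2,4-bis(benzyloxy)phenyl]-6-iodo-3-methoxy-4H-pyran-4-one F2, whose position of substitution can be checked before any squarate is spent. Iodine–magnesium exchange (iPrMgCl·LiCl, THF, −40 °C) would give {6-[2,4-bis(benzyloxy)phenyl]-5-methoxy-4-oxo-4H-pyran-2-yl}magnesium chloride F3. Addition to 6 at −78 °C and aqueous NH4Cl would give 4-{6-[2,4-bis(benzyloxy)phenyl]-5-methoxy-4-oxo-4H-pyran-2-yl}-4-hydroxy-2,3-dimethoxycyclobut-2-en-1-one F4, and methylation of the carbinol under neutral conditions (MeI, Ag2O, MeCN) would lead to 9.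

Step 5. What may go wrong: ionisation of the tertiary allylic methyl ether before ring opening, oxidative loss of the electron-rich hydroquinone monoether in the hot solution, and carry-over of any C5-linked isomer of 9 into the isomeric 8-hydroxy-5-methoxy flavone. The fallback sets out from 8 and comes back at 12. The alkoxide 8 would be protonated (aq. NH4Cl) instead of methylated, to give the carbinol F4 named above. Its thermolysis (p-xylene, 140 °C, Ar; wash with aq. Na2S2O4) is the parent form of this ring expansion and would give 2-[2,4-bis(benzyloxy)phenyl]-5,8-dihydroxy-3,6,7-trimethoxy-4H-chromen-4-one F5. Because both new oxygens are free, a pyranone linked through C5 or through C6 ends in the same hydroquinone. The 5-OH is held in a hydrogen bond to the C4 carbonyl, so methylation of the free 8-OH (Me2SO4 1.05 equiv, K2CO3, acetone, rt, Ar) would give 12.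

Step 3. What may go wrong: protodeboronation of the electron-rich ortho-alkoxy boronic acid and substitution of the vinylogous acyl bromide by aqueous base before coupling. The fallback sets out from 1 and comes back at 5 with the polarity of the coupling reversed. O-Methylation of 1 (MeI, K2CO3, acetone) would give 3-methoxy-4H-pyran-4-one F6. Zincation with TMPZnCl·LiCl at C2, the position flanked by the ring oxygen and the methoxy group, would give (3-methoxy-4-oxo-4H-pyran-2-yl)zinc chloride F7. Negishi coupling with commercial 1-bromo-2,4-bis(benzyloxy)benzene (Pd(OAc)2, SPhos, THF, 50 °C) would give 5 without halogenation, boronic acid or aqueous base.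

**Further compounds**
F1 | step 4 | {6-[2,4-bis(benzyloxy)phenyl]-5-methoxy-4-oxo-4H-pyran-2-yl}zinc chloride | Cl[Zn]c1cc(=O)c(OC)c(-c2ccc(OCc3ccccc3)cc2OCc2ccccc2)o1
F2 | step 4 | 2-[2,4-bis(benzyloxy)phenyl]-6-iodo-3-methoxy-4H-pyran-4-one | COc1c(-c2ccc(OCc3ccccc3)cc2OCc2ccccc2)oc(I)cc1=O
F3 | step 4 | {6-[2,4-bis(benzyloxy)phenyl]-5-methoxy-4-oxo-4H-pyran-2-yl}magnesium chloride | Cl[Mg]c1cc(=O)c(OC)c(-c2ccc(OCc3ccccc3)cc2OCc2ccccc2)o1
F4 | step 4 | 4-{6-[2,4-bis(benzyloxy)phenyl]-5-methoxy-4-oxo-4H-pyran-2-yl}-4-hydroxy-2,3-dimethoxycyclobut-2-en-1-one (racemic) | OC1(c2cc(=O)c(OC)c(-c3ccc(OCc4ccccc4)cc3OCc3ccccc3)o2)C(OC)=C(OC)C1=O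
F5 | step 5 | 2-[2,4-bis(benzyloxy)phenyl]-5,8-dihydroxy-3,6,7-trimethoxy-4H-chromen-4-one | COc1c(OC)c(O)c2c(=O)c(OC)c(-c3ccc(OCc4ccccc4)cc3OCc3ccccc3)oc2c1O
F6 | step 3 | 3-methoxy-4H-pyran-4-one | COc1coccc1=O
F7 | step 3 | (3-methoxy-4-oxo-4H-pyran-2-yl)zinc chloride | COc1c([Zn]Cl)occc1=O
A1 | direct plan | 2-methoxy-1-(2,3,4,5-tetramethoxyphenyl)ethan-1-one | COCC(=O)c1cc(OC)c(OC)c(OC)c1OC
A2 | direct plan | 1-[2,4-bis(benzyloxy)phenyl]-2-methoxy-3-(2,3,4,5-tetramethoxyphenyl)propane-1,3-dione (racemic) | COC(C(=O)c1ccc(OCc2ccccc2)cc1OCc1ccccc1)C(=O)c1cc(OC)c(OC)c(OC)c1OC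
A3 | direct plan | 2-[2,4-bis(benzyloxy)phenyl]-3,5,6,7,8-pentamethoxy-4H-chromen-4-one | COc1c(-c2ccc(OCc3ccccc3)cc2OCc2ccccc2)oc2c(OC)c(OC)c(OC)c(OC)c2c1=O
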